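**Strategy.** Azepine ring B (N4, C5–C9, C9a) is disconnected at C5–C6 and C8–C9. This removes C6–C7–C8 as a three-carbon unit and leaves a pyrrole-fused ring C/lactone D core. Both remaining termini sit on atoms of pyrrole ring A (N4 and C9a) and are 1,4-related, so both can be made cationic: an N4–CH2–OPiv group gives an iminium-type ion at C5, and a C9 carbinol gives an azafulvenium ion. In one flask, (E)-1,3-bis(trimethylsilyl)propene, a propene-1,3-diyl dianion equivalent, should add to both cations (formal [4+3] annulation), closing ring B and setting C9 trans to the C10 ethyl group. The precursor is a tricyclic tetrahydroindole carbinol.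

Key step: step 9

Locants used: ring A = pyrrole (N4, C3, C2, C1, C9a); ring B = azepine (N4, C5–C9, C9a); ring C = C9, C10, C11, C12, C1, C9a; lactone D = O–C11, C12, C13, C14; side-chain lactone = C18 (on C3), C19, C20, C21 and its ring O.

Assumption: in step 14 the enantiomer of the chiral ligand is the one that delivers the (18S) carbinol; this reagent-controlled sense is to be fixed on a model pyrrole aldehyde.

**Step 1**
Reactants: 1 (4R)-4-benzyl-3-butanoyl-1,3-oxazolidin-2-one; 2 ethyl (2E)-4-oxobut-2-enoate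
Product: 4 anti-aldol adduct (4R)-4-benzyl-3-[(2S,3S,4E)-6-ethoxy-2-ethyl-3-hydroxy-6-oxohex-4-enoyl]-1,3-oxazolidin-2-one, via silyl ether 3 (not isolated)
Conditions: MgCl2 (10 mol %), Et3N, Me3SiCl, EtOAc, rt; then TFA (cat.), MeOH
Reagents that add atoms: none
Why: Evans MgCl2-catalysed direct anti-aldol reaction, in which the chelated (Z)-enolate of the (R)-auxiliary should add to the non-enolisable enal through a boat transition state and set C10 and C11 (2,3-anti) under auxiliary control.

**Step 2**
Reactants: 4 anti-aldol adduct; 5 methyl 4-bromo-1H-pyrrole-2-carboxylate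
Product: 7 butenolide methyl 4-[(2R)-2-{(2S)-1-[(4R)-4-benzyl-2-oxo-1,3-oxazolidin-3-yl]-1-oxobutan-2-yl}-5-oxo-2,5-dihydrofuran-3-yl]-1H-pyrrole-2-carboxylate, via Z-hydroxy enoate 6 (not isolated)
Conditions: Pd(OAc)2 (10 mol %), P(o-tol)3, Ag2CO3, DMF, 80 °C
Reagents that add atoms: none
Why: Mizoroki–Heck β-arylation of the (E)-enoate (syn carbopalladation, syn β-hydride elimination) should place the pyrrole trans to the ester, so the C11 hydroxyl ends cis to the ester and lactonises; no stereocentre is formed and C11 is untouched.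

**Step 3**
Reactants: 7 butenolide
Product: 8 cis-lactone methyl 4-[(2S,3S)-2-{(2S)-1-[(4R)-4-benzyl-2-oxo-1,3-oxazolidin-3-yl]-1-oxobutan-2-yl}-5-oxooxolan-3-yl]-1H-pyrrole-2-carboxylate
Conditions: H2 (1 atm), Pd/C, EtOAc, rt
Reagents that add atoms: none
Why: Catalytic hydrogenation of the butenolide from the face opposite the bulky C11 side chain should deliver H12 trans to that chain, setting C12 with the pyrrole cis to the C10 branch (cis-4,5-disubstituted lactone).

**Step 4**
Reactants: 8 cis-lactone imide
Product: 10 (2S)-2-[(2S,3S)-3-(5-methoxycarbonyl-1H-pyrrol-3-yl)-5-oxooxolan-2-yl]butanoic acid, via peroxy acid 9 (not isolated)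
Conditions: LiOH, H2O2, THF/H2O, 0 °C; Na2SO3; then HCl (aq)
Reagents that add atoms: hydrogen peroxide (as LiOOH), OO
Why: Hydroperoxide cleavage of the N-acyl oxazolidinone attacks the exocyclic imide carbonyl, the peracid is reduced by sulfite, and any lactone opened by base recloses on acidification; no stereocentre is touched.

**Step 5**
Reactants: 10 lactone acid
Product: 12 tricyclic keto lactone (pyrrole N–H with CO2Me at C3; ring C with C9 ketone and C10 ethyl; cis-fused lactone D; ethyl and lactone O and lactone CH2 all cis), via mixed anhydride 11 (not isolated)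
Conditions: (CF3CO)2O, TfOH (cat.), CH2Cl2, 0 °C to rt
Reagents that add atoms: none
Why: Intramolecular Friedel–Crafts acylation through the mixed trifluoroacetic anhydride should close six-membered ring C at the free pyrrole α-position (C9a), which only the cis-lactone geometry allows.

**Step 6**
Reactants: 12 tricyclic keto lactone
Product: 13 N-(pivaloyloxymethyl) keto lactone
Conditions: NaH (1 equiv), DMF, 0 °C; ClCH2OPiv
Reagents that add atoms: chloromethyl pivalate, CC(C)(C)C(=O)OCCl
Why: N-alkylation of the acidic pyrrole N–H (one equivalent of base, so the C10 centre next to the ketone is not enolised) installs the N–CH2–OPiv unit whose methylene becomes C5.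

**Step 7**
Reactants: 13 N-(pivaloyloxymethyl) keto lactone
Product: 14 C9 carbinol (major epimer drawn with OH cis to ethyl; both epimers serve)
Conditions: NaBH4, CeCl3·7H2O, MeOH, −40 °C
Reagents that add atoms: none
Why: Luche 1,2-reduction of the 2-acylpyrrole ketone, with hydride entering opposite the C10 ethyl group; the C9 configuration is of no consequence because C9 is ionised in step 9.

**Step 8**
Reactants: 15 allyltrimethylsilane
Product: 17 (E)-1,3-bis(trimethylsilyl)prop-1-ene, via silylallyl lithium 16 (not isolated)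
Conditions: s-BuLi, TMEDA, THF, −78 °C; Me3SiCl
Reagents that add atoms: chlorotrimethylsilane, C[Si](C)(C)Cl
Why: Deprotonation of the allylsilane and γ-silylation of the α-silylallyl anion at its less hindered terminus should give the (E)-1,3-disilylpropene.

**Step 9**
Reactants: 14 C9 carbinol; 17 (E)-1,3-bis(trimethylsilyl)prop-1-ene
Product: 20 annulated tetracycle (ring B closed with a cis C7=C8 olefin; 9R,10R,11R,12S; CO2Me at C3), via azafulvenium triflate 18 (not isolated), via allylsilane 19 (not isolated)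
Conditions: 17 (3 equiv), Me3SiOTf (1.5 equiv), 2,6-di-tert-butyl-4-methylpyridine, CH2Cl2, −78 °C to 0 °C
Reagents that add atoms: none
Why: Proposed new method: Me3SiOTf should ionise the C9 carbinol to the pyrrole-stabilised cation 18, which is captured by the silyl-bearing vinyl carbon of 17 with loss of the allylic silyl group to give the α-silyl allylsilane 19; on warming, the N–CH2–OPiv group should ionise to an N-acyliminium-type ion and the terminal carbon of 19 attacks it with loss of the second silyl group. The closest known reactions are the Hosomi–Sakurai allylation of pyrrolyl and benzylic carbinols, N-acyliminium–allylsilane cyclisations, and the use of 1,3-bis(trimethylsilyl)propene as a propene-1,3-diyl dianion equivalent; their one-flask union on a 1,4-bis-electrophile is new. Ring B closes in a 7-endo allylsilane mode, both olefinic carbons ending in the ring as the cis C7=C8 olefin. C9 is set in the intermolecular step under substrate control: the ethyl group, the lactone oxygen and the lactone CH2 all lie on one face of ring C, so C8 enters from the open face, trans to ethyl. The step needs C–C bond formation to outrun loss of H10 from the cation and protodesilylation of 19, which the excess of 17 and the hindered pyridine base should secure. The C3 ester deactivates the pyrrole so that it does not compete as a nucleophile toward either cation.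

**Step 10**
Reactants: 20 annulated tetracycle
Product: 23 13-methylene lactone of 20, via Mannich base 21 (not isolated), via ammonium iodide 22 (not isolated)
Conditions: LiN(SiMe3)2, THF, −78 °C; CH2=NMe2+ I−; then MeI, MeOH; then NaHCO3 (aq), CH2Cl2
Reagents that add atoms: N,N-dimethylmethyleneiminium iodide, C=[N+](C)C.[I-]
Why: Lactone α-methylenation by the Eschenmoser sequence (aminomethylation of the kinetic C13 enolate, N-methylation, β-elimination); the stereocentre formed at C13 in 21 is destroyed again.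

**Step 11**
Reactants: 23 13-methylene lactone
Product: 24 saturated tetracycle (9R,10R,11R,12S,13S; 13-methyl; CO2Me at C3)
Conditions: H2 (1 atm), Pd/C, EtOAc, rt
Reagents that add atoms: none
Why: Catalytic hydrogenation should add H2 to the exo-methylene from the convex face of the cis-fused bicyclic lactone, placing the C13 methyl on the concave face (13S), and should saturate the C7=C8 olefin in the same operation.

**Step 12**
Reactants: 24 saturated tetracycle
Product: 25 C3 carboxylic acid of 24
Conditions: LiI, pyridine, reflux; then HCl (aq)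
Reagents that add atoms: none
Why: SN2 demethylation of the methyl ester by iodide, which should leave the lactone (secondary alkyl oxygen) and the C13 centre untouched.

**Step 13**
Reactants: 25 C3 carboxylic acid
Product: 27 C3 aldehyde, via decarboxylated pyrrole 26 (not isolated)
Conditions: TFA, 0 °C to rt; then HC(OEt)3; H2O
Reagents that add atoms: triethyl orthoformate, CCOC(OCC)OCC; water, O
Why: Clezy-type decarboxylative formylation: acid-mediated loss of CO2 from the pyrrole-2-carboxylic acid, then orthoformate formylation at the vacated α-position.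

**Step 14**
Reactants: 27 C3 aldehyde; 28 ethyl 2-(bromomethyl)prop-2-enoate
Product: 31 20-methylene bis-lactone (18S), via silyl ether 29 (not isolated), via hydroxy ester 30 (not isolated)
Conditions: CrCl2 (10 mol %), chiral carbazole-bis(oxazoline) ligand, Mn, Me3SiCl, THF, rt; then Bu4NF, THF, 0 °C
Reagents that add atoms: none
Why: Catalytic asymmetric Nozaki–Hiyama–Kishi 2-(alkoxycarbonyl)allylation, in which the ligand-bound allylchromium reagent should add to one face of the aldehyde and set C18 (S); the alkoxide freed by fluoride lactonises without acid, which would ionise the pyrrolyl carbinol.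

**Step 15**
Reactants: 31 20-methylene bis-lactone
Product: 32 bisdehydroneotuberostemonine
Conditions: H2 (1 atm), Rh/Al2O3, EtOAc, rt
Reagents that add atoms: none
Why: Hydrogenation of the α-methylene-γ-butyrolactone from the face opposite the C18 pyrrolyl group should give the cis-2,4 relationship (20S); rhodium is chosen to limit hydrogenolysis of the pyrrolylic C18–O bond.

**Compound list**

1 | (4R)-4-benzyl-3-butanoyl-1,3-oxazolidin-2-one | CCCC(=O)N1[C@H](Cc2ccccc2)COC1=O | starting material
2 | ethyl (2E)-4-oxobut-2-enoate | CCOC(=O)/C=C/C=O | starting material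
3 | O-trimethylsilyl ether of aldol adduct 4 | CC[C@H](C(=O)N1[C@H](Cc2ccccc2)COC1=O)[C@@H](O[Si](C)(C)C)/C=C/C(=O)OCC | intermediate
4 | (4R)-4-benzyl-3-[(2S,3S,4E)-6-ethoxy-2-ethyl-3-hydroxy-6-oxohex-4-enoyl]-1,3-oxazolidin-2-one | CC[C@H](C(=O)N1[C@H](Cc2ccccc2)COC1=O)[C@@H](O)/C=C/C(=O)OCC | intermediate
5 | methyl 4-bromo-1H-pyrrole-2-carboxylate | COC(=O)c1cc(Br)c[nH]1 | starting material
6 | Heck product of 4: (Z)-enoate with the 5-methoxycarbonyl-1H-pyrrol-3-yl group on C12 and the C11 hydroxyl cis to the ester | CC[C@H](C(=O)N1[C@H](Cc2ccccc2)COC1=O)[C@@H](O)/C(c1c[nH]c(C(=O)OC)c1)=C\C(=O)OCC | intermediate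
7 | methyl 4-[(2R)-2-{(2S)-1-[(4R)-4-benzyl-2-oxo-1,3-oxazolidin-3-yl]-1-oxobutan-2-yl}-5-oxo-2,5-dihydrofuran-3-yl]-1H-pyrrole-2-carboxylate | CC[C@H](C(=O)N1[C@H](Cc2ccccc2)COC1=O)[C@H]1OC(=O)C=C1c1c[nH]c(C(=O)OC)c1 | intermediate
8 | methyl 4-[(2S,3S)-2-{(2S)-1-[(4R)-4-benzyl-2-oxo-1,3-oxazolidin-3-yl]-1-oxobutan-2-yl}-5-oxooxolan-3-yl]-1H-pyrrole-2-carboxylate | CC[C@H](C(=O)N1[C@H](Cc2ccccc2)COC1=O)[C@H]1OC(=O)C[C@H]1c1c[nH]c(C(=O)OC)c1 | intermediate
9 | peroxy acid corresponding to 10 | CC[C@H](C(=O)OO)[C@H]1OC(=O)C[C@H]1c1c[nH]c(C(=O)OC)c1 | intermediate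
10 | (2S)-2-[(2S,3S)-3-(5-methoxycarbonyl-1H-pyrrol-3-yl)-5-oxooxolan-2-yl]butanoic acid | CC[C@H](C(=O)O)[C@H]1OC(=O)C[C@H]1c1c[nH]c(C(=O)OC)c1 | intermediate
11 | mixed trifluoroacetic anhydride of 10 | CC[C@H](C(=O)OC(=O)C(F)(F)F)[C@H]1OC(=O)C[C@H]1c1c[nH]c(C(=O)OC)c1 | intermediate
12 | tricyclic keto lactone: N–H pyrrole with CO2Me at C3, C9 ketone, C10 ethyl, cis-fused lactone D; ethyl, lactone O and lactone CH2 all cis | CC[C@H]1[C@H]2OC(=O)C[C@H]2c2cc(C(=O)OC)[nH]c2C1=O | intermediate
13 | N-(pivaloyloxymethyl) derivative of 12 | CC[C@H]1[C@H]2OC(=O)C[C@H]2c2cc(C(=O)OC)n(COC(=O)C(C)(C)C)c2C1=O | intermediate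
14 | C9 carbinol of 13 (major epimer, OH cis to ethyl) | CC[C@H]1[C@H]2OC(=O)C[C@H]2c2cc(C(=O)OC)n(COC(=O)C(C)(C)C)c2[C@H]1O | intermediate
15 | allyltrimethylsilane | C=CC[Si](C)(C)C | starting material
16 | [1-(trimethylsilyl)allyl]lithium | [Li]C(C=C)[Si](C)(C)C | intermediate
17 | (E)-1,3-bis(trimethylsilyl)prop-1-ene | C[Si](C)(C)C/C=C/[Si](C)(C)C | intermediate
18 | C9 pyrrolylcarbinyl (azafulvenium) cation from 14, as triflate | CC[C@H]1[C@H]2OC(=O)C[C@H]2c2cc(C(=O)OC)n(COC(=O)C(C)(C)C)c2[CH+]1.[O-]S(=O)(=O)C(F)(F)F | intermediate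
19 | C9-[1-(trimethylsilyl)allyl] compound, new C9–C8 bond trans to ethyl (mixture at C8) | CC[C@H]1[C@H]2OC(=O)C[C@H]2c2cc(C(=O)OC)n(COC(=O)C(C)(C)C)c2[C@@H]1C(C=C)[Si](C)(C)C | intermediate
20 | annulated tetracycle: rings A–D with cis C7=C8 olefin in ring B, CO2Me at C3 (9R,10R,11R,12S) | CC[C@H]1[C@H]2OC(=O)C[C@H]2c2cc(C(=O)OC)n3c2[C@@H]1/C=C\CC3 | intermediate
21 | 13-(dimethylaminomethyl) lactone (Mannich base of 20) | CC[C@H]1[C@H]2OC(=O)[C@H](CN(C)C)[C@H]2c2cc(C(=O)OC)n3c2[C@@H]1/C=C\CC3 | intermediate
22 | trimethylammonium iodide of 21 | CC[C@H]1[C@H]2OC(=O)[C@H](C[N+](C)(C)C)[C@H]2c2cc(C(=O)OC)n3c2[C@@H]1/C=C\CC3.[I-] | intermediate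
23 | 13-methylene lactone of 20 | CC[C@H]1[C@H]2OC(=O)C(=C)[C@H]2c2cc(C(=O)OC)n3c2[C@@H]1/C=C\CC3 | intermediate
24 | saturated tetracycle with 13-methyl and CO2Me at C3 (9R,10R,11R,12S,13S) | CC[C@H]1[C@H]2OC(=O)[C@@H](C)[C@H]2c2cc(C(=O)OC)n3c2[C@@H]1CCCC3 | intermediate
25 | C3 carboxylic acid of 24 | CC[C@H]1[C@H]2OC(=O)[C@@H](C)[C@H]2c2cc(C(=O)O)n3c2[C@@H]1CCCC3 | intermediate
26 | C3-unsubstituted pyrrole (decarboxylated 25) | CC[C@H]1[C@H]2OC(=O)[C@@H](C)[C@H]2c2ccn3c2[C@@H]1CCCC3 | intermediate
27 | C3 aldehyde | CC[C@H]1[C@H]2OC(=O)[C@@H](C)[C@H]2c2cc(C=O)n3c2[C@@H]1CCCC3 | intermediate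
28 | ethyl 2-(bromomethyl)prop-2-enoate | C=C(CBr)C(=O)OCC | starting material
29 | (18S) O-trimethylsilyl homoallylic ether (ethyl 2-methylene ester side chain on C3) | CC[C@H]1[C@H]2OC(=O)[C@@H](C)[C@H]2c2cc([C@@H](O[Si](C)(C)C)CC(=C)C(=O)OCC)n3c2[C@@H]1CCCC3 | intermediate
30 | (18S) hydroxy ester | CC[C@H]1[C@H]2OC(=O)[C@@H](C)[C@H]2c2cc([C@@H](O)CC(=C)C(=O)OCC)n3c2[C@@H]1CCCC3 | intermediate
31 | 20-methylene bis-lactone (18S) | CC[C@H]1[C@H]2OC(=O)[C@@H](C)[C@H]2c2cc([C@@H]3CC(=C)C(=O)O3)n3c2[C@@H]1CCCC3 | intermediate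
32 | bisdehydroneotuberostemonine | CC[C@H]1[C@H]2OC(=O)[C@@H](C)[C@H]2c2cc([C@@H]3C[C@H](C)C(=O)O3)n3c2[C@@H]1CCCC3 | target

**Total step count:** 15. **Longest linear sequence:** 14 (steps 1–7 and 9–15; step 8 prepares reagent 17).

**Steps most likely to fail**

Step 9 (Proposed new method). The second ionisation, at C5, may be too slow on the ester-deactivated pyrrole. Intermediate 19 could then be lost by protodesilylation, or the C9 cation could eliminate toward C10 before it is trapped. Fallback (ring-closing metathesis in place of the double cation capture): it sets out from 12. Luche reduction (NaBH4, CeCl3·7H2O) should give the N–H carbinol F1. Ionisation with BF3·OEt2 in the presence of CH2=CHBF3K should give the C9-vinyl compound F2, with vinyl trans to ethyl. N-Alkylation with 4-bromobut-1-ene (Cs2CO3, DMF) should give the diene F3. Ring-closing metathesis with second-generation Grubbs catalyst (CH2Cl2, 40 °C) closes ring B at C7=C8, and the route is rejoined at 20.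

Step 2. Migratory insertion into the 1,2-disubstituted enoate may be sluggish. The β-hydroxy imide may undergo retro-aldol cleavage in the hot basic medium, and the allylic alcohol may isomerise to a ketone. Fallback (conjugate addition in place of Heck arylation): it sets out from 4. Silylation (TBSOTf, 2,6-lutidine) should give the silyl ether F4. Rhodium-catalysed 1,4-addition of commercial methyl 4-(4,4,5,5-tetramethyl-1,3,2-dioxaborolan-2-yl)-1H-pyrrole-2-carboxylate ([Rh(OH)(cod)]2, the BINAP enantiomer matched to the 12S centre, K3PO4, dioxane/H2O) should give the β-pyrrolyl ester F5. HF·pyridine removes the silyl group and the hydroxy ester lactonises; the route is rejoined at 8.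

Step 14. The aldehyde is a vinylogous formamide and may react slowly, facial control by the ligand may be poor, and the pyrrolyl carbinol may racemise by ionisation. Fallback (ketone reduction sets C18 instead of C–C addition): it sets out from 27. Indium-mediated Barbier allylation with 28 (In powder, THF/H2O) should give the hydroxy ester F6 as a mixture at C18. Dess–Martin oxidation should give the ketone F7. Corey–Bakshi–Shibata reduction ((R)-2-methyl-CBS-oxazaborolidine, BH3·SMe2) should then give the (18S) alcohol. The route is rejoined at 30, which lactonises to 31 with catalytic DBU.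

**Further compounds**

F1 | step 9 | N–H C9 carbinol (reduced 12; OH cis to ethyl drawn) | CC[C@H]1[C@H]2OC(=O)C[C@H]2c2cc(C(=O)OC)[nH]c2[C@H]1O
F2 | step 9 | N–H C9-vinyl compound (vinyl trans to ethyl) | CC[C@H]1[C@H]2OC(=O)C[C@H]2c2cc(C(=O)OC)[nH]c2[C@@H]1C=C
F3 | step 9 | N-(but-3-enyl) C9-vinyl diene | CC[C@H]1[C@H]2OC(=O)C[C@H]2c2cc(C(=O)OC)n(CCC=C)c2[C@@H]1C=C
F4 | step 2 | O-tert-butyldimethylsilyl ether of 4 | CC[C@H](C(=O)N1[C@H](Cc2ccccc2)COC1=O)[C@@H](O[Si](C)(C)C(C)(C)C)/C=C/C(=O)OCC
F5 | step 2 | β-pyrrolyl ester (conjugate adduct of F4, 12S) | CC[C@H](C(=O)N1[C@H](Cc2ccccc2)COC1=O)[C@@H](O[Si](C)(C)C(C)(C)C)[C@@H](CC(=O)OCC)c1c[nH]c(C(=O)OC)c1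
F6 | step 14 | hydroxy ester, mixture of C18 epimers | CC[C@H]1[C@H]2OC(=O)[C@@H](C)[C@H]2c2cc(C(O)CC(=C)C(=O)OCC)n3c2[C@@H]1CCCC3
F7 | step 14 | C18 ketone | CC[C@H]1[C@H]2OC(=O)[C@@H](C)[C@H]2c2cc(C(=O)CC(=C)C(=O)OCC)n3c2[C@@H]1CCCC3
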